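**Plan**

- Retrosynthesis first cuts the two outer CH2 bridges on both sides: the CH2–C4 bond to each propionylfilicinic acid end unit (quinone-methide capture) and the inner-ring C–CH2 bond (phenolic Mannich reaction).
- It then cuts the two aryl–C(=O)Et bonds (Friedel–Crafts) and the four O–ethyl bonds, leaving bis(2,4-diethoxy-6-hydroxyphenyl)methane.
- Both inner benzene rings are then opened together: in each ring the bonds C(OH)–C(CH2) and C(OEt)–CH are cut, giving one five-carbon skipped bis-ynol ether and two 3-ethoxycyclobutenones.
- Enabling feature: each inner ring is a 1,3,5-trioxygenated benzene whose CH2-bearing carbon lies between two O-bearing carbons. The C(CH2)–C(O) edge maps onto an ynol ether C≡C, the other four carbons (C–OH, CH, C–O, CH) onto a 3-alkoxyvinylketene, and the single CH2 carries two such edges.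
- Forward: ethoxyacetylene gives the skipped diyne and the cyclobutenone; the two inner rings form one after the other in one flask; then acylation, de-ethylation, aminomethylation and union with two end units, whose ring comes from dearomative gem-dimethylation of flopropione.
- Stereochemistry: the target has no stereocentre; only the regiochemistry of the two ketene–ynol ether cycloadditions has to be controlled.

Key step: step 5

Remark: the end units of the target are drawn as one enol tautomer of an acylfilicinic acid; the route is taken to deliver that tautomeric system.
Remark: formaldehyde is used as paraformaldehyde in step 1 and as formalin in step 9; ethoxyacetylene is used as its commercial hexane solution.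

**Route**

Step 1
Reactants: 1 ethoxyacetylene; 2 formaldehyde (as paraformaldehyde)
Product: 4 3-ethoxyprop-2-yn-1-ol, via lithium ethoxyacetylide 3 (not isolated)
Conditions: n-BuLi, THF, −78 °C; (CH2O)n, −78 °C to rt; H2O quench, no acid
Reagents that add atoms: none
Why: Lithiation of the terminal ynol ether and 1,2-addition of the acetylide to formaldehyde (acetylide hydroxymethylation) is routine, and a neutral aqueous quench should keep the acid-labile product from Meyer–Schuster rearrangement.

Step 2
Reactants: 4 3-ethoxyprop-2-yn-1-ol
Product: 5 3-bromo-1-ethoxyprop-1-yne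
Conditions: CBr4, PPh3, CH2Cl2, −30 to 0 °C; pentane trituration, filtration through basic alumina, used at once as a cold solution
Reagents that add atoms: carbon tetrabromide, BrC(Br)(Br)Br
Why: The Appel reaction converts the primary propargylic alcohol into the bromide by SN2 attack of bromide on the alkoxyphosphonium ion under neutral conditions, which the acid-sensitive ynol ether should tolerate if the ionisable product is kept cold and used directly.

Step 3
Reactants: 5 3-bromo-1-ethoxyprop-1-yne; 1 ethoxyacetylene (excess)
Product: 6 1,5-diethoxypenta-1,4-diyne
Conditions: CuI (10 mol %), Bu4NI (10 mol %), K2CO3, DMF, 0 °C to rt; chromatography on Et3N-deactivated silica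
Reagents that add atoms: none
Why: Copper-catalysed coupling of a terminal alkyne with a propargylic halide under carbonate base (SN2 attack of the copper acetylide) is the standard mild route to 1,4-diynes, and K2CO3 is too weak to isomerise the doubly propargylic CH2 of the product.

Step 4
Reactants: 1 ethoxyacetylene; 7 acetyl chloride
Product: 9 3-ethoxycyclobut-2-en-1-one, via ketene 8 (not isolated)
Conditions: Et3N, MeCN, 0 °C to rt
Reagents that add atoms: none
Why: Ketene generated by dehydrochlorination of acetyl chloride should undergo thermal [2+2] cycloaddition with the electron-rich ynol ether, the ketene carbonyl carbon bonding to the unsubstituted alkyne carbon, which is the known way to 3-alkoxycyclobutenones.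

Step 5
Reactants: 6 1,5-diethoxypenta-1,4-diyne; 9 3-ethoxycyclobut-2-en-1-one (2.5 equiv)
Product: 16 bis(2,4-diethoxy-6-hydroxyphenyl)methane, via vinylketene 10 (not isolated), via vinylcyclobutenone 11 (not isolated), via dienylketene 12 (not isolated), via monoannulated phenol 13 (not isolated), via second vinylcyclobutenone 14 (not isolated), via second dienylketene 15 (not isolated)
Conditions: degassed PhMe (0.3 M), 80 °C, Ar, base-washed glass; then K2CO3, MeOH, rt
Reagents that add atoms: none
Why: Proposed new method: heating opens cyclobutenone 9 by 4π electrocyclic cleavage to vinylketene 10, whose ketene carbon bonds to the nucleophilic CH2-bearing carbon of one ynol ether of 6 in a [2+2] cycloaddition to give vinylcyclobutenone 11, which reopens (4π) to dienylketene 12. Each benzene ring is closed by thermal disrotatory 6π electrocyclisation of its dienylketene (bond from the ketene carbon to the terminal CH2 of the ethoxyvinyl group) followed by enolisation, first 12 to phenol 13 and then, after the same sequence at the second ynol ether through 14, 15 to 16. The closest known reaction type is the Danheiser benzannulation of cyclobutenones with alkoxy- and siloxyalkynes to 2-substituted resorcinol monoethers; a 3-alkoxycyclobutenone reacting twice on a skipped bis-ynol ether is not precedented. No stereocentre is created in 16, and the transient one at C4 of 11 and 14 is erased on ring opening. The selectivity required is the orientation of both ketene–alkyne cycloadditions, secured by the polarisation of the ynol ether (the oxygen makes the carbon remote from it nucleophilic toward the ketene carbonyl carbon), which places the bridge carbon between the new OH and the alkyne-derived OEt and the cyclobutenone OEt para to it. Neutral, base-free heating at 80 °C should spare the doubly propargylic CH2 and stay below the retro-ene loss of ethylene from ethyl ynol ethers, excess 9 drives the second annulation, and the final methanolysis returns any phenol acylated by surplus 10.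

Step 6
Reactants: 16 bis(2,4-diethoxy-6-hydroxyphenyl)methane
Product: 17 1,1′-[methylenebis(4,6-diethoxy-2-hydroxybenzene-3,1-diyl)]bis(propan-1-one)
Conditions: EtCOCl (2.2 equiv), TiCl4 (3 equiv), CH2Cl2, −20 to 0 °C; ice water
Reagents that add atoms: propionyl chloride, CCC(Cl)=O
Why: Friedel–Crafts acylation through the titanium phenoxide should deliver the acyl group ortho to the free OH of each trioxygenated ring, the first acyl group deactivates its ring against a second acylation, and the isomer acylated between the two ethoxy groups would converge on the same compound in step 7.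

Step 7
Reactants: 17 1,1′-[methylenebis(4,6-diethoxy-2-hydroxybenzene-3,1-diyl)]bis(propan-1-one)
Product: 18 1,1′-[methylenebis(2,4,6-trihydroxybenzene-3,1-diyl)]bis(propan-1-one) (methylenebis-propionylphloroglucinol)
Conditions: BBr3 (10 equiv), CH2Cl2, −78 °C to rt; ice water
Reagents that add atoms: none
Why: BBr3 cleaves aryl ethyl ethers by O-coordination and SN2 attack of bromide on the ethyl group (Lewis acid ether dealkylation), the ethers next to the ketone being assisted by chelation, while the acyl groups make the rings poor enough to resist protodealkylation at the CH2 bridge.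

Step 8
Reactants: 19 flopropione (1-(2,4,6-trihydroxyphenyl)propan-1-one)
Product: 20 propionylfilicinic acid (3,5-dihydroxy-6,6-dimethyl-2-propanoylcyclohexa-2,4-dien-1-one)
Conditions: NaOMe (3.5 equiv), MeI (2.2 equiv), MeOH, 0 °C to rt; dilute HCl
Reagents that add atoms: iodomethane, CI
Why: Dearomative geminal C-methylation of the acylphloroglucinol polyanion with iodomethane is the classical entry to acylfilicinic acids, the second methyl group entering at the already methylated carbon, with under- and over-methylated by-products removed by crystallisation.

Step 9
Reactants: 18 methylenebis-propionylphloroglucinol; 2 formaldehyde (37 % aqueous)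
Product: 21 1,1′-{methylenebis[5-(dimethylaminomethyl)-2,4,6-trihydroxybenzene-3,1-diyl]}bis(propan-1-one)
Conditions: Me2NH (40 % aq.) premixed with formalin (2.2 equiv each), EtOH, 0 °C to rt; used crude
Reagents that add atoms: dimethylamine, CNC
Why: The phenolic Mannich reaction aminomethylates the single free, doubly ortho-hydroxylated position of each ring, and premixing amine and formaldehyde makes the iminium ion rather than free formaldehyde the electrophile so that methylene bridging between rings is suppressed.

Step 10
Reactants: 21 bis-Mannich base; 20 propionylfilicinic acid (2.4 equiv)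
Product: 22 target, bis{2,4,6-trihydroxy-3-propanoyl-5-[(2,6-dihydroxy-3,3-dimethyl-4-oxo-5-propanoylcyclohexa-1,5-dien-1-yl)methyl]phenyl}methane
Conditions: 1,4-dioxane, 90 °C, N2 sweep; crystallisation
Reagents that add atoms: none
Why: Thermal loss of dimethylamine from the phenolic Mannich base gives an ortho-quinone methide that is trapped at C4 of the acidic acylfilicinic acid by conjugate addition (Mannich-base alkylation of a 1,3-dicarbonyl), and because every ring carbon of 21 is substituted only the cross-coupled product can form.

**Compound list**

1 | ethoxyacetylene | CCOC#C | starting material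
2 | formaldehyde (paraformaldehyde or formalin) | C=O | starting material
3 | lithium ethoxyacetylide (not isolated) | [Li]C#COCC | intermediate
4 | 3-ethoxyprop-2-yn-1-ol | CCOC#CCO | intermediate
5 | 3-bromo-1-ethoxyprop-1-yne | CCOC#CCBr | intermediate
6 | 1,5-diethoxypenta-1,4-diyne | CCOC#CCC#COCC | intermediate
7 | acetyl chloride | CC(Cl)=O | starting material
8 | ketene (not isolated) | C=C=O | intermediate
9 | 3-ethoxycyclobut-2-en-1-one | CCOC1=CC(=O)C1 | intermediate
10 | 3-ethoxybuta-1,3-dien-1-one, the vinylketene (not isolated) | C=C(OCC)C=C=O | intermediate
11 | racemic 3-ethoxy-4-(1-ethoxyethenyl)-2-(3-ethoxyprop-2-yn-1-yl)cyclobut-2-en-1-one (not isolated) | CCOC#CCC1=C(OCC)C(C(=C)OCC)C1=O | intermediate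
12 | (3E)-3,5-diethoxy-2-(3-ethoxyprop-2-yn-1-yl)hexa-1,3,5-trien-1-one (not isolated) | CCOC#CCC(=C=O)/C(OCC)=C\C(=C)OCC | intermediate
13 | 3,5-diethoxy-2-(3-ethoxyprop-2-yn-1-yl)phenol (not isolated) | CCOC#CCc1c(O)cc(OCC)cc1OCC | intermediate
14 | racemic 2-[(2,4-diethoxy-6-hydroxyphenyl)methyl]-3-ethoxy-4-(1-ethoxyethenyl)cyclobut-2-en-1-one (not isolated) | CCOc1cc(O)c(CC2=C(OCC)C(C(=C)OCC)C2=O)c(OCC)c1 | intermediate
15 | (3E)-2-[(2,4-diethoxy-6-hydroxyphenyl)methyl]-3,5-diethoxyhexa-1,3,5-trien-1-one (not isolated) | CCOc1cc(O)c(CC(=C=O)/C(OCC)=C\C(=C)OCC)c(OCC)c1 | intermediate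
16 | bis(2,4-diethoxy-6-hydroxyphenyl)methane | CCOc1cc(O)c(Cc2c(O)cc(OCC)cc2OCC)c(OCC)c1 | intermediate
17 | 1,1′-[methylenebis(4,6-diethoxy-2-hydroxybenzene-3,1-diyl)]bis(propan-1-one) | CCC(=O)c1c(O)c(Cc2c(O)c(C(=O)CC)c(OCC)cc2OCC)c(OCC)cc1OCC | intermediate
18 | 1,1′-[methylenebis(2,4,6-trihydroxybenzene-3,1-diyl)]bis(propan-1-one) | CCC(=O)c1c(O)cc(O)c(Cc2c(O)cc(O)c(C(=O)CC)c2O)c1O | intermediate
19 | flopropione, 1-(2,4,6-trihydroxyphenyl)propan-1-one | CCC(=O)c1c(O)cc(O)cc1O | starting material
20 | propionylfilicinic acid, 3,5-dihydroxy-6,6-dimethyl-2-propanoylcyclohexa-2,4-dien-1-one | CCC(=O)C1=C(O)C=C(O)C(C)(C)C1=O | intermediate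
21 | 1,1′-{methylenebis[5-(dimethylaminomethyl)-2,4,6-trihydroxybenzene-3,1-diyl]}bis(propan-1-one) | CCC(=O)c1c(O)c(CN(C)C)c(O)c(Cc2c(O)c(CN(C)C)c(O)c(C(=O)CC)c2O)c1O | intermediate
22 | bis{2,4,6-trihydroxy-3-propanoyl-5-[(2,6-dihydroxy-3,3-dimethyl-4-oxo-5-propanoylcyclohexa-1,5-dien-1-yl)methyl]phenyl}methane | CCC(=O)C1=C(O)C(Cc2c(O)c(Cc3c(O)c(CC4=C(O)C(C)(C)C(=O)C(C(=O)CC)=C4O)c(O)c(C(=O)CC)c3O)c(O)c(C(=O)CC)c2O)=C(O)C(C)(C)C1=O | target

**Count**

Total: 10 steps. Longest linear sequence: 8 steps (1, 2, 3, 5, 6, 7, 9, 10) from ethoxyacetylene; steps 4 and 8 are side branches.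

**Steps most likely to fail**

Step 5. Three processes could defeat the double annulation:
- the phenol formed in the first annulation may add across the remaining ynol ether, closing a cyclic ketene acetal before the second vinylketene arrives;
- the skipped diyne may isomerise prototropically to an allenyne;
- the vinylketene may dimerise faster than it is trapped.

The fallback uses known chemistry and sets out from flopropione 19 and formaldehyde 2. Classical phenol–formaldehyde condensation (excess 19, formalin, aqueous NaOH, 0 °C, then acidification) joins two acylphloroglucinol rings through CH2 and comes back to the route at 18. Steps 6 and 7 are then not needed. No compound outside the list is made (F0).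

Step 2. The bromide may ionise to an alkoxy-stabilised propargyl/allenyl cation and then polymerise or hydrolyse before or during the coupling of step 3. The fallback avoids any propargylic halide by bringing in the bridge carbon at the carbinol oxidation level. It sets out from lithium ethoxyacetylide 3.
- Two equivalents of 3 add to ethyl formate (THF, −78 to 0 °C) to give 1,5-diethoxypenta-1,4-diyn-3-ol F1.
- F1 is silylated without acidic contact (TBSCl, imidazole, DMF) to 3-(tert-butyldimethylsilyloxy)-1,5-diethoxypenta-1,4-diyne F2.
- F2 is heated with 9 as in step 5 to give tert-butyl[bis(2,4-diethoxy-6-hydroxyphenyl)methoxy]dimethylsilane F3; this annulation is as unprecedented as step 5 itself.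
- Ionic hydrogenation (Et3SiH, CF3CO2H, CH2Cl2, −40 °C) removes the doubly benzylic oxygen, and the sequence comes back to the route at 16.

Step 10. Reversible methylene transfer under heat (retro-Mannich and retro-Michael exchange of CH2 bridges) may scramble the units into homodimers, and re-addition of dimethylamine to the quinone methide may stall conversion. The fallback reverses the roles of the partners and sets out from 20. Mannich reaction of 20 with formaldehyde 2 and dimethylamine (EtOH, rt) gives 4-(dimethylaminomethyl)-3,5-dihydroxy-6,6-dimethyl-2-propanoylcyclohexa-2,4-dien-1-one F4. Two equivalents of F4 are heated with 18 (dioxane, 80 °C), so that the enone methide from the end unit is captured by the one free ring carbon of each inner ring. This comes back to the route at 22.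

**Further compounds**

F0 | step 5 | none | none
F1 | step 2 | 1,5-diethoxypenta-1,4-diyn-3-ol | CCOC#CC(O)C#COCC
F2 | step 2 | 3-(tert-butyldimethylsilyloxy)-1,5-diethoxypenta-1,4-diyne | CCOC#CC(O[Si](C)(C)C(C)(C)C)C#COCC
F3 | step 2 | tert-butyl[bis(2,4-diethoxy-6-hydroxyphenyl)methoxy]dimethylsilane | CCOc1cc(O)c(C(O[Si](C)(C)C(C)(C)C)c2c(O)cc(OCC)cc2OCC)c(OCC)c1
F4 | step 10 | 4-(dimethylaminomethyl)-3,5-dihydroxy-6,6-dimethyl-2-propanoylcyclohexa-2,4-dien-1-one | CCC(=O)C1=C(O)C(CN(C)C)=C(O)C(C)(C)C1=O
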